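**Assumptions:**
- The SMILES is read as the all-cis isomer (2R,3S,3aS,5R): 2-aryl, 3-methyl, 3a-allyl and 5-OMe all sit on one face.
- Ketone 6 is bought as a catalogue compound.

## Retrosynthetic overview

1. Target 10 is the flat trienone 8 plus two H₂ equivalents, all delivered to the face opposite the angular allyl: ionic hydrogenation of C2=C3 (10 ⇐ 9) and 1,4-reduction of C4=C5 with kinetic C5 protonation (9 ⇐ 8).
2. 8 ⇐ quinone monoketal 5 + enol silane 7: enantioselective C3–C3a bond formation at the allyl-bearing carbon, then cyclodehydration (C7a–O1–C2) closes the furan ring.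
3. 5 ⇐ 2-allyl-4,5-dimethoxyphenol 4 by oxidative dearomatization; 4 ⇐ 3,4-dimethoxyphenol + allyl bromide (O-allylation, Claisen); 7 ⇐ propiophenone 6.
4. Ring order: the carbocycle is the dearomatized arene; the O-heterocycle is closed onto it second. C3a is the only catalyst-set stereocentre; C5, C3 and C2 are relayed from it.

## Route

**Step 1**
Reactants: 1 (3,4-dimethoxyphenol), 2 (allyl bromide)
Product: 3, 4-(allyloxy)-1,2-dimethoxybenzene
Conditions: K2CO3, acetone, reflux
Reagents that add atoms: allyl bromide, C=CCBr
Why: Williamson O-allylation of the phenoxide; no stereochemistry.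

**Step 2**
Reactants: 3
Product: 4, 2-allyl-4,5-dimethoxyphenol
Conditions: PhNEt2, 190 °C
Reagents that add atoms: none
Why: Aromatic Claisen rearrangement to the less hindered ortho position (para to the 3-OMe); the minor 2-allyl-3,4-dimethoxy isomer is removed by chromatography.

**Step 3**
Reactants: 4
Product: 5, 2-allyl-4,4,5-trimethoxycyclohexa-2,5-dien-1-one
Conditions: PhI(OAc)2, MeOH, 0 °C
Reagents that add atoms: methanol, CO
Why: Hypervalent-iodine oxidative dearomatization; methanol traps the phenoxonium ion para to OH at the methoxy-bearing carbon to give the achiral p-quinone monoketal.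

**Step 4**
Reactants: 6 (1-(3,4,5-trimethoxyphenyl)propan-1-one)
Product: 7, (Z)-trimethyl{[1-(3,4,5-trimethoxyphenyl)prop-1-en-1-yl]oxy}silane
Conditions: TMSOTf, Et3N, CH2Cl2, 0 °C
Reagents that add atoms: trimethylsilyl triflate, C[Si](C)(C)OS(=O)(=O)C(F)(F)F
Why: Soft enolization/O-silylation of an aryl ethyl ketone (Z-enol silane); the geometry is inconsequential because C3 becomes sp2 again in 8.

**Step 5 (key step)**
Reactants: 5, 7
Product: 8, (3aS)-3a-allyl-5-methoxy-3-methyl-2-(3,4,5-trimethoxyphenyl)benzofuran-6(3aH)-one
Conditions: confined chiral IDPi Brønsted acid (2 mol %, enantiomer chosen to give 3aS), toluene, −78 °C; then TsOH·H2O (5 mol %), CH2Cl2, 0 °C; work up cold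
Reagents that add atoms: none
Why: Proposed new method: the in-situ silylated IDPi removes a ketal methoxide from 5 to give the 2-allyl-4,5-dimethoxyphenoxonium (vinylogous oxocarbenium) ion paired with the chiral anion, and 7 attacks the allyl-bearing ring carbon (the site that reacts in the known acid-promoted quinone-monoketal/propenylarene (3+2) condensations; C7 is an enol-ether carbon and not electrophilic) on the face left open by the anion, setting C3a (S) as the only stereocentre; silyl return gives the 1,4-dicarbonyl, which TsOH cyclodehydrates (ring carbonyl O onto the aryl ketone, net loss of MeOH from the vinylogous ester) to the flat enol-ether dienone 8; closest known reaction types are Lewis-acid Mukaiyama-type couplings of quinone monoketals and silylium counteranion-directed asymmetric Mukaiyama additions to oxocarbenium ions.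

**Step 6**
Reactants: 8
Product: 9, (3aS,5R)-3a-allyl-5-methoxy-3-methyl-2-(3,4,5-trimethoxyphenyl)-4,5-dihydrobenzofuran-6(3aH)-one
Conditions: [(Ph3P)CuH]6 (cat.), PhSiH3, toluene, 0 °C; then AcOH/TBAF, THF, −78 °C
Reagents that add atoms: none
Why: Cu–H conjugate (1,4) reduction: hydride adds to C4 of the α-methoxy enone arm (the other arm is a β-alkoxy-deactivated vinylogous ester; the allyl group and the enol ether are inert), and the silyl enol ether is protonated at C5 under kinetic control on the face opposite the pseudo-axial 3a-allyl, giving 5R (OMe cis to allyl).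

**Step 7**
Reactants: 9
Product: 10, (2R,3S,3aS,5R)-3a-allyl-5-methoxy-3-methyl-2-(3,4,5-trimethoxyphenyl)-3,3a,4,5-tetrahydrobenzofuran-6(2H)-one
Conditions: Et3SiH, CF3CO2H, CH2Cl2, −40 → −10 °C; cold NaHCO3 quench
Reagents that add atoms: none
Why: Ionic hydrogenation of the 2-aryl enol ether: C3 is protonated anti to the angular allyl to give the aryl-stabilised C2 oxocarbenium ion, which takes hydride from the same open face (anti to the allyl and to the new 3-Me), so 3-Me and 2-Ar end up cis to the allyl (3S, 2R); the monosubstituted alkene and the vinylogous ester are not reduced under these conditions.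

## Compound list

1 | 3,4-dimethoxyphenol | COc1ccc(O)cc1OC | starting material
2 | allyl bromide | C=CCBr | starting material
3 | 4-(allyloxy)-1,2-dimethoxybenzene | C=CCOc1ccc(OC)c(OC)c1 | intermediate
4 | 2-allyl-4,5-dimethoxyphenol | C=CCc1cc(OC)c(OC)cc1O | intermediate
5 | 2-allyl-4,4,5-trimethoxycyclohexa-2,5-dien-1-one | C=CCC1=CC(OC)(OC)C(OC)=CC1=O | intermediate
6 | 1-(3,4,5-trimethoxyphenyl)propan-1-one | CCC(=O)c1cc(OC)c(OC)c(OC)c1 | starting material
7 | (Z)-trimethyl{[1-(3,4,5-trimethoxyphenyl)prop-1-en-1-yl]oxy}silane | C/C=C(\O[Si](C)(C)C)c1cc(OC)c(OC)c(OC)c1 | intermediate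
8 | (3aS)-3a-allyl-5-methoxy-3-methyl-2-(3,4,5-trimethoxyphenyl)benzofuran-6(3aH)-one | C=CC[C@@]12C=C(OC)C(=O)C=C1OC(c1cc(OC)c(OC)c(OC)c1)=C2C | intermediate
9 | (3aS,5R)-3a-allyl-5-methoxy-3-methyl-2-(3,4,5-trimethoxyphenyl)-4,5-dihydrobenzofuran-6(3aH)-one | C=CC[C@@]12C[C@@H](OC)C(=O)C=C1OC(c1cc(OC)c(OC)c(OC)c1)=C2C | intermediate
10 | (2R,3S,3aS,5R)-3a-allyl-5-methoxy-3-methyl-2-(3,4,5-trimethoxyphenyl)-3,3a,4,5-tetrahydrobenzofuran-6(2H)-one | C=CC[C@@]12C[C@@H](OC)C(=O)C=C1O[C@@H](c1cc(OC)c(OC)c(OC)c1)[C@H]2C | target

## Step count and risks

Total steps: 7. Longest linear sequence: 6 (1 → 3 → 4 → 5 → 8 → 9 → 10).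

Three steps most likely to fail:

1. **Step 5.** Enantiofacial control by a chiral anion over a delocalized phenoxonium ion is unprecedented. C-closure to bicyclo[3.2.1] by-products can compete, and 8 is prone to aromatizing allyl shifts if warmed or left in acid.
   Fallback: move the stereocontrol to a chelating quinone. Oxidize 4 to 2-allyl-5-methoxy-1,4-benzoquinone and add 7 under a stoichiometric chiral Ti(IV)–TADDOLate, which binds the C=O/OMe pair next to the reacting enone carbon. Cyclodehydrate, then O-methylate the resulting 5-hydroxy dienone to 8. If that also fails, run the coupling racemically with TMSOTf and resolve 8 by chiral SFC.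

2. **Step 7.** The acid window is narrow. The acyl-like enol ether must be C-protonated without ionizing the benzylic C2–O1 bond of the product (reductive ring opening or C2 epimerization) and without epimerizing C5.
   Fallback: switch from the ionic to a radical manifold. A neutral Mn–H or Co–H HAT hydrogenation with PhSiH3 adds H• to C3 to give the benzylic, α-oxy C2 radical, and both hydrogens still arrive on the face opposite the allyl.

3. **Step 6.** The α-methoxy enone is a sluggish hydride acceptor. The C5 configuration rests only on kinetic protonation, and the wanted epimer (OMe syn-axial to allyl) is probably the less stable one.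
   Fallback: make C5 the last stereocentre. Take the C5 mixture through step 7, regenerate the α′-enolate of the vinylogous ester (LDA, −78 °C) and reprotonate with a bulky proton donor. Alternatively, perform step 7 on 8 first and the conjugate reduction last.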